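Remark 1 (convention): germacrane numbering of the target is used for every intermediate (ring carbons C1–C10, lactone carbons C11–C13 with the ring oxygen on C6, C14 on C10, C15 on C4).
Remark 2 (catalyst): the enantiomer of the TADDOL catalyst that gives (R)-4 is used in step 1.

## Structural features

The target is a heliangolide-type germacranolide: a ten-membered carbocycle (C1–C10) trans-fused at C6/C7 to an α-methylene-γ-butyrolactone (ring C). The carbocycle holds one endocyclic double bond, the (Z)-trisubstituted C4=C5 alkene that carries C15. There are five stereocentres: the contiguous triad C6 (lactone O), C7 (lactone C) and C8 (isobutyrate), the allylic carbinol C3, and the tertiary methyl carbinol C10, whose oxygen is 1,3-anti to the C8 oxygen. The exocyclic enoate is a Michael acceptor and can migrate into the ring. The C8 ester sits next to the lactone oxygen, so acyl transfer or trans-lactonisation is possible, and the C10 tertiary alcohol and the C3 allylic alcohol are acid-sensitive. The real difficulty is the medium ring with a ring-cis trisubstituted alkene (strain, entropy and E/Z control on direct closure), together with relating the remote centres C3 and C10 to the C6–C8 triad. The feature exploited is that the two carbinol carbons C3 and C8 lie exactly across the ring, five bonds apart in either direction. A C3–C8 bond therefore turns the macrocycle into a bicyclo[4.4.0]decane. Ring A (C3, C4, C5, C6, C7, C8) must hold the C4=C5 alkene cis, ring B (C3, C2, C1, C10, C9, C8) carries C10, and cleaving that bond as a 1,2-diol returns oxygen to both C3 and C8.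

## Logic of the disconnections

26 back to 25: the C3–H bond is cut (allylic alcohol back to the (Z)-enone). C3 is the only stereocentre with no neighbour to lean on, so it is set last by a catalyst-controlled carbonyl reduction. The demand is facial control at a ketone flanked by CH2 (C2) and an α-methylalkenyl group (C4).

25 back to 24 and 23: the C8 ester C–O bond and then the C8–H bond are cut. With a ketone at C8, the C10 tertiary hydroxyl is β to it and can deliver hydride internally, which fixes the 8,10-anti relationship. The demand is that only the β-hydroxy ketone is reduced and that the C3 enone is left alone.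

23 back to 22 (key disconnection): a bond is added between the two carbonyl carbons C3 and C8, which turns the ten-membered 3,8-dione into a ring-fusion 1,2-diol of a bicyclo[4.4.0]decene. The gain is that the medium ring, the Z geometry of C4=C5 and the oxygen at C3 and C8 all come from one scission of a decalin-type diol made by six-membered-ring chemistry. The C3 and C8 configurations of 22 are irrelevant because both carbons become sp2. The demand on the forward step is a clean glycol cleavage beside a free tertiary alcohol, two alkenes and the lactone.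

22 back to 21 and 18: the three silyl ethers and the C11=C13 bond are cut, with C13 coming from an iminium salt. The methylene group is introduced at 18, the last intermediate without a ketone, so that the lactone α-protons are the only acidic C–H bonds.

18 back to 16: the C3–C4 bond is cut (vinyl metal plus ketone), which opens ring A. The same bond would close the ten-membered ring in a conventional macrocyclisation; here it closes a cyclohexene. The demand is an iodine cis to C6 on the C4=C5 double bond and an organometallic that tolerates the lactone.

16 back to 14, 13 and 12: the C4=C5 bond is cut (aldehyde plus the α-iodo ylide from 15, which brings C4, C15 and the iodine). The C5 aldehyde goes back to the alcohol, and the C1–C2 single bond and the free C5 hydroxyl go back to an enone and a benzyl ether, removed together by one hydrogenation.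

12 back to 10: the C8–O bond is cut. The C1=C2 double bond of the enone leaves C8 as the only enolisable position, so the oxygen can only go to C8.

10 back to 7 and 9: the C7–C8 bond is cut (enolate plus butenolide). The C6 stereocentre of 9 sets C7 by anti addition, which gives the trans-lactone. The demand is a single Michael addition without a second, intramolecular one.

7 back to 6, 4, and 1 plus 2: the C10–O bond goes back to a C10–CHO bond (oxidative rearrangement with retention), and ring B is opened by a Diels–Alder disconnection that creates C10 as the only stereocentre. 9 goes back to commercial 8 by one O-benzylation.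

## Other disconnections considered

Alternative 1: cut C6–C7 and the lactone C–O bond (the first idea for an α-methylene lactone on a macrocycle). The forward key step is an intramolecular chromium- or zinc-mediated allylation of the (Z)-enal in bromo ester A1, which would close the ten-membered ring and lactonise to A2. The closure has to pay the full medium-ring penalty at a conjugated (Z)-enal. C6 and C7 would be formed together under the influence of C8 alone, so up to four diastereomers are possible. C3, C8 and C10 would all have to be built into an open chain beforehand. The chosen plan makes only six-membered rings and sets C7 from C6 in a rigid butenolide.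

Alternative 2: cut C4=C5. The forward key step is ring-closing metathesis of diene A3 straight to 26. A trisubstituted alkene in a ten-membered ring is among the hardest metathesis closures: oligomerisation should compete, the exocyclic enoate is a third alkene, and the Z geometry would rest on ring strain alone. In the chosen plan the same double bond is enclosed in a cyclohexene, so its geometry is not in question.

Alternative 3: cut C2–C3 and reconnect C5–C10, i.e. an anionic oxy-Cope ring expansion of the 1,2-dialkenylcyclohexanol A4 to the cyclodec-5-enone A5. This maps the C10 oxygen and the C4=C5 alkene well. However, the Z alkene requires the cis-dialkenyl isomer to react through one of two competing chair transition states. C3 would then have to be oxidised afterwards at an allylic CH2 with unknown regio- and stereochemistry. The C10 methyl group would have to be added to a ring ketone without a directing group, and the lactone in A4 is enolisable under the basic conditions. The chosen scission places oxygen at C3 and C8 automatically and leaves C10 untouched.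

Key step: step 13

## Steps

Step 1
Reactants: 1 (E)-3-(tert-butyldimethylsilyloxy)-N,N-dimethylbuta-1,3-dien-1-amine; 2 methacrolein
Product: 4 (R)-1-methyl-4-oxocyclohex-2-ene-1-carbaldehyde, via endo amino silyl enol ether cycloadduct 3 (not isolated)
Conditions: 1-naphthyl-TADDOL (20 mol%, whichever antipode gives (R)-4), toluene, −80 °C; then AcCl, CH2Cl2/Et2O, −78 °C
Reagents that add atoms: none
Why: Hydrogen-bond-catalysed enantioselective Diels–Alder reaction of an aminosilyloxydiene with an α-substituted acrolein; the ortho/endo mode places the new quaternary carbon (C10) para to the silyloxy carbon (C3), the catalyst antipode sets C10, and acetyl chloride then expels the amine to give the enone.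

Step 2
Reactants: 4 (R)-1-methyl-4-oxocyclohex-2-ene-1-carbaldehyde
Product: 6 (R)-4-hydroxy-4-methylcyclohex-2-en-1-one, via formate ester 5 (not isolated)
Conditions: mCPBA, CH2Cl2, 0 °C to rt; then K2CO3 (cat.), MeOH, 0 °C
Reagents that add atoms: 3-chloroperoxybenzoic acid (mCPBA), OOC(=O)c1cccc(Cl)c1
Why: Baeyer–Villiger oxidation of an aldehyde on a tertiary allylic carbon, in which the tertiary group migrates with retention so C10 keeps its configuration; the electron-poor enone alkene should not be epoxidised, and the formate is removed by methanolysis.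

Step 3
Reactants: 6 (R)-4-hydroxy-4-methylcyclohex-2-en-1-one
Product: 7 (R)-4-methyl-4-(triethylsilyloxy)cyclohex-2-en-1-one
Conditions: Et3SiOTf, 2,6-lutidine, CH2Cl2, −78 to 0 °C
Reagents that add atoms: triethylsilyl trifluoromethanesulfonate, CC[Si](CC)(CC)OS(=O)(=O)C(F)(F)F
Why: Standard silylation of a tertiary alcohol with a silyl triflate; the ether masks the C10 hydroxyl until step 12.

Step 4
Reactants: 8 (S)-5-(hydroxymethyl)furan-2(5H)-one
Product: 9 (S)-5-(benzyloxymethyl)furan-2(5H)-one
Conditions: benzyl 2,2,2-trichloroacetimidate, TfOH (cat.), CH2Cl2/cyclohexane, 0 °C to rt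
Reagents that add atoms: benzyl 2,2,2-trichloroacetimidate, ClC(Cl)(Cl)C(=N)OCc1ccccc1
Why: Acid-catalysed O-benzylation with the imidate avoids base, which would deprotonate the γ-position of the butenolide and erase C6.

Step 5
Reactants: 7 (R)-4-methyl-4-(triethylsilyloxy)cyclohex-2-en-1-one; 9 (S)-5-(benzyloxymethyl)furan-2(5H)-one
Product: 10 (4R,5S)-5-(benzyloxymethyl)-4-[(5R)-5-methyl-2-oxo-5-(triethylsilyloxy)cyclohex-3-en-1-yl]oxolan-2-one (C8 epimers, drawn as one)
Conditions: LiN(i-Pr)2, THF, −78 °C; then 9, −78 °C; AcOH quench at −78 °C
Reagents that add atoms: none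
Why: Kinetic deprotonation of 7 can only occur at C8 (C2 is sp2, C10 has no hydrogen), and Michael addition of this enolate to the butenolide anti to the C6 substituent sets C7 and the trans-lactone; the cold quench is meant to stop the lactone enolate before it adds to the hindered enone carbon C1.

Step 6
Reactants: 10 Michael adduct
Product: 12 C8-(triethylsilyloxy) enone (10 with OSiEt3 on the now quaternary C8, drawn with C8–O trans to C10–O on ring B), via triethylsilyl dienol ether 11 (not isolated)
Conditions: Et3SiOTf, Et3N, CH2Cl2, 0 °C; then mCPBA, CH2Cl2, −20 to 0 °C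
Reagents that add atoms: triethylsilyl trifluoromethanesulfonate, CC[Si](CC)(CC)OS(=O)(=O)C(F)(F)F; 3-chloroperoxybenzoic acid (mCPBA), OOC(=O)c1cccc(Cl)c1
Why: Soft enolisation can only give the C3=C8 dienol ether (the enone double bond blocks the other side), and Rubottom oxidation of this electron-rich double bond with silyl migration places the oxygen on C8; either C8 epimer is acceptable because C8 becomes a ketone in step 13.

Step 7
Reactants: 12 C8-(triethylsilyloxy) enone
Product: 13 saturated ketone with free C5 primary alcohol (C1–C2 single bond, benzyl group removed)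
Conditions: H2 (1 atm), Pd/C (10%), EtOAc, rt
Reagents that add atoms: none
Why: Heterogeneous hydrogenation saturates the enone C1=C2 bond, which has done its blocking job, and hydrogenolyses the benzyl ether in the same operation; silyl ethers, ketone and lactone are inert in ethyl acetate.

Step 8
Reactants: 13 keto alcohol
Product: 14 C5 aldehyde
Conditions: Dess–Martin periodinane, CH2Cl2, 0 °C to rt
Reagents that add atoms: none
Why: Dess–Martin oxidation of the primary alcohol under near-neutral conditions, chosen so that the α-acyloxy aldehyde carbon C6 does not epimerise; the aldehyde is used at once.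

Step 9
Reactants: 14 C5 aldehyde; 15 ethyltriphenylphosphonium iodide
Product: 16 (Z)-vinyl iodide (C5H=C4(I)CH3 with iodine cis to C6)
Conditions: 15, n-BuLi, THF, rt; I2, −78 °C; NaN(SiMe3)2, −20 °C; then 14, −78 °C
Reagents that add atoms: iodine, II
Why: Stork–Zhao-type Wittig olefination with the α-iodo ylide, which should give the (Z)-2-iodoalk-2-ene; the aldehyde reacts in preference to the α-quaternary C3 ketone, and the iodine cis to C6 is the geometry that ring A needs.

Step 10
Reactants: 16 (Z)-vinyl iodide
Product: 18 tricyclic C3 trimethylsilyl ether (rings A, B and C; drawn with C3–O cis to C8–O), via tricyclic tertiary allylic alcohol 17 (not isolated)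
Conditions: CrCl2 (6 equiv), NiCl2 (2 mol%), DMSO, rt; aqueous work-up; crude 17 then Me3SiOTf, 2,6-lutidine, CH2Cl2, −78 to 0 °C
Reagents that add atoms: trimethylsilyl trifluoromethanesulfonate, C[Si](C)(C)OS(=O)(=O)C(F)(F)F
Why: Intramolecular Nozaki–Hiyama–Kishi addition of the vinylchromium species (trivalent chromium) to the C3 ketone closes cyclohexene ring A without touching the lactone; the C4=C5 alkene is now ring-locked cis, either C3 epimer is acceptable, and the silyl cap prevents silyl migration and trans-lactonisation in step 11.

Step 11
Reactants: 18 tricyclic tris(silyl ether)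
Product: 21 α-methylene lactone tris(silyl ether), via C11 dimethylaminomethyl lactone 19 (not isolated), via trimethylammonium iodide 20 (not isolated)
Conditions: LiN(i-Pr)2, THF, −78 °C; CH2=NMe2 I, −78 to 0 °C; then MeI, MeOH/THF, rt; then NaHCO3 (aq), EtOAc, rt
Reagents that add atoms: N,N-dimethylmethyleneiminium iodide (Eschenmoser's salt), C=[N+](C)C.[I-]; iodomethane (methyl group of 20 only), CI
Why: Lactone enolate Mannich reaction followed by quaternisation and elimination, the standard α-methylenation of trans-fused γ-lactones; in 18 the C11 protons are the only acidic C–H bonds.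

Step 12
Reactants: 21 α-methylene lactone tris(silyl ether)
Product: 22 tricyclic triol (free OH on C3, C8 and C10)
Conditions: HF·pyridine, pyridine, THF, 0 °C to rt
Reagents that add atoms: none
Why: Fluoride cleavage of the three silyl ethers; the pyridine buffer protects the tertiary allylic C3 alcohol from ionisation and the enoate from addition.

Step 13
Reactants: 22 tricyclic triol
Product: 23 ten-membered (Z)-3,8-dione (C3 enone, C8 ketone, free C10 OH, α-methylene lactone)
Conditions: Pb(OAc)4 (1.1 equiv), CH2Cl2, −20 to 0 °C
Reagents that add atoms: none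
Why: Criegee glycol cleavage: the vicinal tertiary diol forms a cyclic diester of tetravalent lead, which fragments in a two-electron step to the two ketones and Pb(OAc)2 (divalent lead). The closest known reaction type is the cleavage of decalin-4a,8a-diols to cyclodecane-1,6-diones. No ring is closed by bond formation: the ten-membered ring appears when the zero-atom bridge C3–C8 of the bicyclo[4.4.0]decene is cut, so no ring-closing transition state and no medium-ring entropy penalty are involved. No stereocentre is created; the C3 and C8 centres are destroyed, so all C3/C8 epimers of 22 converge on one dione. The Z geometry of C4=C5 is inherited from cyclohexene ring A, and C6, C7 and C10 are not touched. The step needs chemoselectivity for the 1,2-diol over the isolated C10 tertiary alcohol and the two alkenes; this rests on the chelating diol being the only group able to form the cyclic lead diester at low temperature. The drawn cis-diol should react fastest, and a trans epimer is expected to cleave more slowly by the acyclic pathway. The product is kept free of base, because C7–H is α to the new C8 ketone and β to the lactone oxygen, and is reduced directly in step 14.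

Step 14
Reactants: 23 ten-membered 3,8-dione
Product: 24 8-hydroxy 3-ketone (C8 configured as in 26)
Conditions: Me4NBH(OAc)3, MeCN/AcOH (1:1), −30 °C
Reagents that add atoms: none
Why: Evans–Saksena reduction: the boron binds the C10 oxygen and hydride is delivered internally through a six-membered chair in which the ten-membered ring bridges C7 and C1 on the same side, which corresponds to the 8,10-anti diol; the C3 enone has no β-hydroxyl group and should not be reduced by this mild reagent in acid.

Step 15
Reactants: 24 8-hydroxy 3-ketone
Product: 25 8-isobutyrate 3-ketone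
Conditions: (i-PrCO)2O, DMAP (cat.), pyridine, CH2Cl2, 0 °C
Reagents that add atoms: isobutyric anhydride, CC(C)C(=O)OC(=O)C(C)C
Why: Acylation of the only secondary alcohol; the tertiary C10 hydroxyl is too hindered to react under these conditions, and prompt acylation prevents trans-lactonisation to O8.

Step 16
Reactants: 25 8-isobutyrate 3-ketone
Product: 26 (3S,4Z,6R,7R,8R,10S)-3,10-dihydroxy-8-isobutyryloxygermacra-4,11(13)-dien-12,6-olide (target)
Conditions: (R)-2-methyl-CBS-oxazaborolidine (1 equiv), catecholborane (3 equiv), toluene/CH2Cl2, −78 °C
Reagents that add atoms: none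
Why: Corey–Bakshi–Shibata reduction: the α-methylalkenyl side (C4) acts as the large group and C2H2 as the small one, so the (R)-catalyst should give the (3S)-alcohol; the enoate and the esters are inert to catecholborane at this temperature.

## Compound list

1 | (E)-3-(tert-butyldimethylsilyloxy)-N,N-dimethylbuta-1,3-dien-1-amine | CN(C)/C=C/C(=C)O[Si](C)(C)C(C)(C)C | starting material
2 | methacrolein | CC(=C)C=O | starting material
3 | endo cycloadduct, 2-(dimethylamino)-1-methyl-4-(tert-butyldimethylsilyloxy)cyclohex-3-ene-1-carbaldehyde | CC(C)(C)[Si](C)(C)OC1=C[C@H](N(C)C)[C@](C)(C=O)CC1 | intermediate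
4 | (R)-1-methyl-4-oxocyclohex-2-ene-1-carbaldehyde | O=C1C=C[C@](C)(C=O)CC1 | intermediate
5 | (R)-1-methyl-4-oxocyclohex-2-en-1-yl formate | O=C1C=C[C@](C)(OC=O)CC1 | intermediate
6 | (R)-4-hydroxy-4-methylcyclohex-2-en-1-one | O=C1C=C[C@](C)(O)CC1 | intermediate
7 | (R)-4-methyl-4-(triethylsilyloxy)cyclohex-2-en-1-one | O=C1C=C[C@](C)(O[Si](CC)(CC)CC)CC1 | intermediate
8 | (S)-5-(hydroxymethyl)furan-2(5H)-one | O=C1C=C[C@@H](CO)O1 | starting material
9 | (S)-5-(benzyloxymethyl)furan-2(5H)-one | O=C1C=C[C@@H](COCc2ccccc2)O1 | intermediate
10 | (4R,5S)-5-(benzyloxymethyl)-4-[(5R)-5-methyl-2-oxo-5-(triethylsilyloxy)cyclohex-3-en-1-yl]oxolan-2-one (C8 epimers, one drawn) | O=C1O[C@H](COCc2ccccc2)[C@H](C1)[C@@H]3C[C@@](C)(O[Si](CC)(CC)CC)C=CC3=O | intermediate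
11 | triethylsilyl dienol ether of 10 (C3–OSiEt3, C3=C8, C1=C2) | O=C1O[C@H](COCc2ccccc2)[C@H](C1)C3=C(O[Si](CC)(CC)CC)C=C[C@](C)(O[Si](CC)(CC)CC)C3 | intermediate
12 | C8-(triethylsilyloxy) enone (C8 quaternary, C8–O trans to C10–O) | O=C1O[C@H](COCc2ccccc2)[C@H](C1)[C@@]3(O[Si](CC)(CC)CC)C[C@@](C)(O[Si](CC)(CC)CC)C=CC3=O | intermediate
13 | saturated C3 ketone with C5 primary alcohol | O=C1O[C@H](CO)[C@H](C1)[C@@]3(O[Si](CC)(CC)CC)C[C@@](C)(O[Si](CC)(CC)CC)CCC3=O | intermediate
14 | C5 aldehyde | O=C1O[C@H](C=O)[C@H](C1)[C@@]3(O[Si](CC)(CC)CC)C[C@@](C)(O[Si](CC)(CC)CC)CCC3=O | intermediate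
15 | ethyltriphenylphosphonium iodide | CC[P+](c1ccccc1)(c1ccccc1)c1ccccc1.[I-] | starting material
16 | (Z)-vinyl iodide (C5H=C4(I)CH3, iodine cis to C6) | O=C1O[C@H](/C=C(/C)I)[C@H](C1)[C@@]3(O[Si](CC)(CC)CC)C[C@@](C)(O[Si](CC)(CC)CC)CCC3=O | intermediate
17 | tricyclic tertiary allylic alcohol (C3–OH cis to C8–O; C8, C10 silyl ethers) | C1C(=O)O[C@@H]2C=C(C)[C@]3(O)CC[C@](C)(O[Si](CC)(CC)CC)C[C@]3(O[Si](CC)(CC)CC)[C@@H]12 | intermediate
18 | tricyclic C3 trimethylsilyl ether | C1C(=O)O[C@@H]2C=C(C)[C@]3(O[Si](C)(C)C)CC[C@](C)(O[Si](CC)(CC)CC)C[C@]3(O[Si](CC)(CC)CC)[C@@H]12 | intermediate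
19 | C11-(dimethylaminomethyl) lactone | CN(C)C[C@@H]1C(=O)O[C@@H]2C=C(C)[C@]3(O[Si](C)(C)C)CC[C@](C)(O[Si](CC)(CC)CC)C[C@]3(O[Si](CC)(CC)CC)[C@@H]12 | intermediate
20 | C11-(trimethylammoniomethyl) lactone iodide | C[N+](C)(C)C[C@@H]1C(=O)O[C@@H]2C=C(C)[C@]3(O[Si](C)(C)C)CC[C@](C)(O[Si](CC)(CC)CC)C[C@]3(O[Si](CC)(CC)CC)[C@@H]12.[I-] | intermediate
21 | α-methylene lactone tris(silyl ether) | C=C1C(=O)O[C@@H]2C=C(C)[C@]3(O[Si](C)(C)C)CC[C@](C)(O[Si](CC)(CC)CC)C[C@]3(O[Si](CC)(CC)CC)[C@@H]12 | intermediate
22 | tricyclic triol (C3, C8 ring-fusion diol, C10 OH) | C=C1C(=O)O[C@@H]2C=C(C)[C@]3(O)CC[C@](C)(O)C[C@]3(O)[C@@H]12 | intermediate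
23 | ten-membered (4Z)-3,8-dione, C6, C7, C10 as in 26 | C=C1C(=O)O[C@@H]2/C=C(/C)C(=O)CC[C@](C)(O)CC(=O)[C@@H]12 | intermediate
24 | 8-hydroxy 3-ketone, C8 as in 26 | C=C1C(=O)O[C@@H]2/C=C(/C)C(=O)CC[C@](C)(O)C[C@@H](O)[C@@H]12 | intermediate
25 | 8-isobutyrate 3-ketone | C=C1C(=O)O[C@@H]2/C=C(/C)C(=O)CC[C@](C)(O)C[C@@H](OC(=O)C(C)C)[C@@H]12 | intermediate
26 | (3S,4Z,6R,7R,8R,10S)-3,10-dihydroxy-8-isobutyryloxygermacra-4,11(13)-dien-12,6-olide | C=C1C(=O)O[C@@H]2/C=C(/C)[C@@H](O)CC[C@](C)(O)C[C@@H](OC(=O)C(C)C)[C@@H]12 | target

## Step count and least certain steps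

Total step count: 16. Longest linear sequence: 15 (steps 1–3 and 5–16; step 4 is the side branch).

Step 13 (key step). The most likely failure is decomposition of the freshly released dione rather than the scission itself. C7–H is α to the C8 ketone and allylic to the exocyclic enoate, with the lactone oxygen in the β-position, so elimination of the lactone carboxylate or migration of the C11=C13 double bond into the ring can follow; a C3/C8-trans epimer may also cleave slowly. The fallback removes the acidifying methylene group from the scission stage by moving the methylenation to the end. It sets out from 18: HF·pyridine gives the saturated-lactone triol F1; Pb(OAc)4 gives the dione F2; Me4NBH(OAc)3 gives the 8-alcohol F3; isobutyric anhydride gives the ester F4; the reduction of step 16 gives 11,13-dihydro-26 F5; Me3SiOTf/2,6-lutidine gives the bis(trimethylsilyl) ether F6. The sequence of step 11 (LiN(i-Pr)2, Eschenmoser's salt, MeI, NaHCO3) then gives the methylene lactone F7, in which the lactone CH2 is expected to be deprotonated in preference to the isobutyrate methine. Citric acid in methanol removes the silyl groups, and the route is rejoined at 26.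

Step 5. The lactone enolate formed by the first Michael addition may add to C1 of the enone within the same molecule (double Michael addition to a bicyclo[2.2.2]octanone), or the enolate may act as a base on the γ-proton of 9 and erase C6. The fallback masks the enone before the carbon–carbon bond is made. It sets out from 7: thiophenol and Et3N give the β-phenylthio ketone F8; LiN(i-Pr)2 and 9 give the Michael adduct F9, which has no enone to be attacked; mCPBA at −78 °C gives the sulfoxide F10; heating in toluene with CaCO3 eliminates benzenesulfenic acid towards C2 (C10 has no hydrogen) and rejoins the route at 10.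

Step 10. The vinylchromium species may fail to add to the hindered α-quaternary C3 ketone, so that protodeiodination or enolisation wins. The fallback closes ring A by metathesis of a six-membered ring instead. It sets out from 14: Ph3P=CH2 gives the vinyl lactone F11; CH2=C(CH3)MgBr with CeCl3 at −78 °C adds to the ketone to give the diene alcohol F12; the second-generation Grubbs catalyst, RuCl2(=CHPh)(H2IMes)(PCy3), closes the trisubstituted cyclohexene and rejoins the route at 17, which is silylated to 18 as in step 10.

Step 16. The conformation of the ten-membered ring may override the catalyst and give poor facial selectivity, and the ketone may be partly masked as the transannular hemiketal with the C10 hydroxyl, which would slow the reduction. The fallback accepts the substrate's own preference and corrects it by inversion. It sets out from 25: NaBH4/CeCl3 gives the C3 epimer F13; Mitsunobu reaction with chloroacetic acid, PPh3 and diisopropyl azodicarboxylate gives the inverted chloroacetate F14; thiourea and NaHCO3 remove the chloroacetyl group in the presence of the isobutyrate and the lactone and rejoin the route at 26.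

## Further compounds

F1 | step 13 | saturated-lactone triol (22 without the C13 methylene) | C1C(=O)O[C@@H]2C=C(C)[C@]3(O)CC[C@](C)(O)C[C@]3(O)[C@@H]12
F2 | step 13 | 11,13-dihydro 3,8-dione | C1C(=O)O[C@@H]2/C=C(/C)C(=O)CC[C@](C)(O)CC(=O)[C@@H]12
F3 | step 13 | 11,13-dihydro 8-hydroxy 3-ketone | C1C(=O)O[C@@H]2/C=C(/C)C(=O)CC[C@](C)(O)C[C@@H](O)[C@@H]12
F4 | step 13 | 11,13-dihydro 8-isobutyrate 3-ketone | C1C(=O)O[C@@H]2/C=C(/C)C(=O)CC[C@](C)(O)C[C@@H](OC(=O)C(C)C)[C@@H]12
F5 | step 13 | 11,13-dihydro-26 | C1C(=O)O[C@@H]2/C=C(/C)[C@@H](O)CC[C@](C)(O)C[C@@H](OC(=O)C(C)C)[C@@H]12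
F6 | step 13 | 3,10-bis(trimethylsilyl) ether of 11,13-dihydro-26 | C1C(=O)O[C@@H]2/C=C(/C)[C@@H](O[Si](C)(C)C)CC[C@](C)(O[Si](C)(C)C)C[C@@H](OC(=O)C(C)C)[C@@H]12
F7 | step 13 | 3,10-bis(trimethylsilyl) ether of 26 | C=C1C(=O)O[C@@H]2/C=C(/C)[C@@H](O[Si](C)(C)C)CC[C@](C)(O[Si](C)(C)C)C[C@@H](OC(=O)C(C)C)[C@@H]12
F8 | step 5 | 4-methyl-3-(phenylthio)-4-(triethylsilyloxy)cyclohexan-1-one (C1 epimers, one drawn) | O=C1C[C@@H](Sc2ccccc2)[C@](C)(O[Si](CC)(CC)CC)CC1
F9 | step 5 | Michael adduct of F8 and 9 | O=C1O[C@H](COCc2ccccc2)[C@H](C1)[C@@H]3C[C@@](C)(O[Si](CC)(CC)CC)[C@H](Sc4ccccc4)CC3=O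
F10 | step 5 | sulfoxide of F9 | O=C1O[C@H](COCc2ccccc2)[C@H](C1)[C@@H]3C[C@@](C)(O[Si](CC)(CC)CC)[C@H](S(=O)c4ccccc4)CC3=O
F11 | step 10 | C6 vinyl lactone ketone | O=C1O[C@H](C=C)[C@H](C1)[C@@]3(O[Si](CC)(CC)CC)C[C@@](C)(O[Si](CC)(CC)CC)CCC3=O
F12 | step 10 | C3 isopropenyl tertiary alcohol diene | O=C1O[C@H](C=C)[C@H](C1)[C@@]3(O[Si](CC)(CC)CC)C[C@@](C)(O[Si](CC)(CC)CC)CC[C@@]3(O)C(C)=C
F13 | step 16 | C3 epimer of 26 | C=C1C(=O)O[C@@H]2/C=C(/C)[C@H](O)CC[C@](C)(O)C[C@@H](OC(=O)C(C)C)[C@@H]12
F14 | step 16 | 3-O-chloroacetate of 26 | C=C1C(=O)O[C@@H]2/C=C(/C)[C@@H](OC(=O)CCl)CC[C@](C)(O)C[C@@H](OC(=O)C(C)C)[C@@H]12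
A1 | alternative 1 | open-chain (Z)-enal allylic bromide with C3 and C10 triethylsilyl ethers | O=C/C=C(/C)[C@@H](O[Si](CC)(CC)CC)CC[C@](C)(O[Si](CC)(CC)CC)C[C@@H](OC(=O)C(C)C)/C=C(\CBr)C(=O)OC
A2 | alternative 1 | 3,10-bis(triethylsilyl) ether of 26 | C=C1C(=O)O[C@@H]2/C=C(/C)[C@@H](O[Si](CC)(CC)CC)CC[C@](C)(O[Si](CC)(CC)CC)C[C@@H](OC(=O)C(C)C)[C@@H]12
A3 | alternative 2 | seco diene with C6 vinyl and C3 isopropenyl carbinol | C=C1C(=O)O[C@H](C=C)[C@H]1[C@H](OC(=O)C(C)C)C[C@@](C)(O)CC[C@H](O)C(C)=C
A4 | alternative 3 | cis-1-vinyl-2-isopropenylcyclohexanol fused to the lactone, C8 triethylsilyl ether | C1C(=O)O[C@@H]2[C@@H](C(C)=C)[C@@](O)(C=C)C[C@@H](O[Si](CC)(CC)CC)[C@@H]12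
A5 | alternative 3 | (4Z)-cyclodec-4-en-10-one lactone, C8 triethylsilyl ether | C1C(=O)O[C@@H]2/C=C(/C)CCCC(=O)C[C@@H](O[Si](CC)(CC)CC)[C@@H]12
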